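## Analysis of the target

The target (22) is 2-[(3S,5R)-3,5-dimethyl-5-[(2R,5E,9E)-2-methyl-10-phenyldeca-5,9-dien-1-yl]-1,2-dioxolan-3-yl]acetic acid. The ring is numbered O1, O2, C3, C4, C5 throughout, also for intermediates, and side-chain atoms are primed.

- Both ring carbons next to oxygen are fully substituted: C3 carries CH3 and CH2CO2H, C5 carries CH3 and the chain C1′–C10′, and C4 is a bare methylene between them.
- The chain holds the third stereocentre, C2′ (R), and two isolated E alkenes, C5′=C6′ and the styrenyl C9′=C10′.
- C3 (S) and C5 (R) are 1,3-related across C4. The two ring methyl groups are trans, so CH2CO2H is trans to the chain and cis to the C5 methyl. C2′ is β to C5 in an open chain and cannot be relied on to control it.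
- Sensitive groups are the O–O bond (no hydrogenation, hydride, phosphine or low-valent metal), the β-peroxy carbonyl unit (E1cB ring opening under base) and the two alkenes (no late radical or electrophilic oxygenation).
- The difficulty is two tetrasubstituted C–O stereocentres on a peroxide, each of which must tell CH3 from CH2R. Neither has a hydrogen, so nothing can be corrected by epimerisation, and both oxygens must arrive as a peroxide because a tertiary alcohol cannot be converted into a peroxide with stereocontrol.
- The feature the route exploits: C3–C4–C5 together with O1–O2 is at the oxidation level of a β-methyl enone plus H2O2. C3 is the carbonyl carbon, C4 the α-carbon and C5 the β-carbon.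

## Retrosynthetic reasoning

22 from 20. The acid is released last from its methyl ester 20 through the salt 21. No skeletal bond changes.

C5′=C6′. Ester 20 is cut at the isolated E alkene into aldehyde 12 and sulfone 18, used as its anion 19. This alkene is four bonds from the nearest stereocentre, the cut places the styrene in 18, and it leaves a peroxide fragment with no other alkene in the chain while the ring is built. The forward reaction must give E and must spare the O–O bond and the β-peroxy ester.

C5′ aldehyde. Aldehyde 12 is traced back, through ozonide 11, to the isopropylidene end of 10. The terminus inherited from 1 thus masks the aldehyde through four steps without a protecting group.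

C3–CH2 (exocyclic). Ester 10 is cut into cation 9 and nucleophile 8, with 9 coming from peroxyketal 7. This makes C3 trigonal, so no configuration at C3 has to be carried into the step and any mixture converges. Only C5 must be set beforehand. In the forward direction 8 must add to the face of 9 anti to the chain.

O1–C5 and O2–C3 (key disconnection). Peroxyketal 7 goes back to hemiketal 6, its open form 5, and enone 4. The ring carbons C3, C4 and C5 of 6 are the carbonyl, α- and β-carbons of 4. The O1–O2 unit is brought in intact by the peroxide reagent of step 3, bonded first to C5 (conjugate addition, giving 5) and then to C3 (ring closure to 6). One retrosynthetic move removes the ring, the peroxide and the C5 stereocentre and leaves an acyclic dienone with a single stereocentre. In the forward direction a chiral amine catalyst must choose one face of a trisubstituted enone, so 4 is needed as one geometric isomer.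

C5–CH3 and C4–C3. Enone 4 is cut at its alkene: syn addition of a methyl–aluminium bond to alkyne 2 gives 3, and acylation of 3 gives 4. The E geometry is then fixed by mechanism, not by separation. Alkyne 2 comes from 1 by one-carbon homologation. The carbons of 1 map as follows: C1 becomes ring C5, C2 becomes C1′, C3 becomes C2′ (R, never touched), C4 and C5 become C3′ and C4′, and C6 becomes C5′.

Sulfone 18. It goes back to sulfide 17, which is cut at S–C into bromide 15 and thiol 16. Bromide 15 is cut at its styrenyl alkene into 13 and 14.

## Alternatives that were turned down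

Alternative 1: the textbook route, disconnecting O2–C3 by intramolecular oxa-Michael addition. The 1,1-disubstituted alkene A1 would be hydroperoxidised under cobalt/silane/dioxygen conditions to hydroperoxy enoate A2, which closes to 10 under base. It was turned down for four reasons:
- The C5–O bond forms through a tertiary radical, so C5 is uncontrolled.
- The 5-exo closure sets C3 under only the weak CH3/CH2R bias, so four isomers form and one is wanted.
- The radical oxygenation cannot distinguish the 1,1-disubstituted alkene of A1 from its isopropylidene and its enoate.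
- A1 has a doubly allylic methylene that would drift into conjugation, and it costs as many steps as 4.

Alternative 2: a (3+2) annulation that forms C4–C5 and O2–C3 together. Silylperoxy ketal A3 would be ionised by a Lewis acid to a silylperoxy carbenium ion, which alkene A4 attacks; the tertiary cation is trapped by the peroxide oxygen to give 10 in one step. This is the most convergent option, but it was turned down:
- The cation is planar at C5 and sees only C2′, so C5 forms without control.
- C3 is fixed in the ring closure with the same weak bias as in the chosen route.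
- The isopropylidene of A3 can attack the cation intramolecularly through a six-membered ring, so the chain would need a different, protected terminus and more steps.
- No catalyst-controlled version can be defended.

Alternative 3: disconnection of both exocyclic C–C bonds (C3–CH2 and C5–C1′) from the achiral bis-peroxyketal A5, made from a commercial 1,3-diketone. Two successive peroxycarbenium substitutions would follow, the first with 8 to give A6, the second bringing in the chain trans to the first. It was turned down:
- A6 forms as a racemate and nothing sets the absolute configuration, so a resolution would be needed.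
- The chain could only enter as a π-nucleophile (allylsilane or enol ether). C2′ would then have to be created afterwards by asymmetric reduction next to an O–O bond and two other alkenes, where hydrogenation is excluded.
- The chiral-pool source of C2′ would be given up.

Key step: step 3

Assumption: in step 3 the quinine-derived catalyst is taken to deliver the peroxide to the Re face of the β-carbon of 4, by analogy with E-β-monosubstituted enones; if the sense proves opposite, its quinidine-derived pseudoenantiomer is used with no other change.

## Steps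

Step 1
Reactants: 1 (R)-(+)-citronellal
Product: 2 (4R)-4,8-dimethylnon-7-en-1-yne
Conditions: dimethyl (1-diazo-2-oxopropyl)phosphonate, K2CO3, MeOH, 0 °C → rt
Reagents that add atoms: dimethyl (1-diazo-2-oxopropyl)phosphonate (Ohira–Bestmann reagent), CC(=O)C(=[N+]=[N-])P(=O)(OC)OC
Why: Seyferth–Gilbert homologation in the Ohira–Bestmann variant turns the aldehyde into the terminal alkyne and adds the carbon that becomes ring C4. The stereocentre is β to the carbonyl and cannot epimerise under K2CO3/MeOH.

Step 2
Reactants: 2 (4R)-4,8-dimethylnon-7-en-1-yne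
Product: 4 (3E,6R)-4,6,10-trimethylundeca-3,9-dien-2-one, via alkenyldimethylalane 3 (not isolated)
Conditions: Me3Al, Cp2ZrCl2 (cat.), CH2Cl2, 0 °C → rt; volatiles evaporated; then AcCl, Pd(PPh3)4 (cat.), THF, 0 °C → rt
Reagents that add atoms: trimethylaluminium, C[Al](C)C; acetyl chloride, CC(=O)Cl
Why: Zirconium-catalysed carboalumination (Negishi) adds CH3 and Al syn across the terminal alkyne with Al at the terminus, and the trisubstituted alkene does not take part. Palladium-catalysed acylation of the alkenyl–Al bond goes with retention, so the enone should form as the single E isomer.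

Step 3
Reactants: 4 (3E,6R)-4,6,10-trimethylundeca-3,9-dien-2-one
Product: 6 (5R)-5-[(2R)-2,6-dimethylhept-5-en-1-yl]-3,5-dimethyl-1,2-dioxolan-3-ol (both C3 epimers), via β-hydroperoxy ketone 5 (not isolated)
Conditions: 9-amino(9-deoxy)epiquinine (10 mol %), CCl3CO2H (20 mol %), 50% aq. H2O2, 1,4-dioxane, 30 °C
Reagents that add atoms: hydrogen peroxide, OO
Why: Proposed new method: the primary amine of the catalyst condenses with the methyl ketone of 4 to an α,β-unsaturated iminium ion paired with trichloroacetate, the protonated quinuclidine binds H2O2 and delivers it to the Re face of the β-carbon (the future ring C5), and hydrolysis of the β-peroxy enamine releases 5. The hydroperoxide of 5 then adds to its own ketone (5-exo-trig hemiketalisation), so the 1,2-dioxolane is closed with O1–C5 made in the conjugate addition and O2–C3 in the ring closure. The closest known reaction type is the amine-salt-catalysed hydroperoxidation of acyclic β-monosubstituted enones to cyclic peroxyhemiketals with this catalyst class, together with the epoxidation of β,β-disubstituted cyclic enones under the same iminium activation, which shows that H2O2 can attack a fully substituted β-carbon; what is new is asking an acyclic β,β-disubstituted enone to stop at the hydroperoxide stage. C5 is set by the catalyst, and the remote acyclic C2′ centre is expected to have little say; the hemiketal carbon C3 forms as a mixture, which does not matter because step 5 erases it. Face selectivity at the β-carbon relies on the single E geometry of 4 from step 2, in which the chain takes the place of the β-substituent and CH3 that of H in the known substrates. Hydroperoxide over epoxide relies on the mild temperature and absence of base, so that the peroxy enamine is protonated and hydrolysed before it can close the oxirane. Chemoselectivity relies on the fact that an isolated trisubstituted alkene does not react with H2O2 without a metal or peracid.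

Step 4
Reactants: 6 (5R)-5-[(2R)-2,6-dimethylhept-5-en-1-yl]-3,5-dimethyl-1,2-dioxolan-3-ol
Product: 7 (5R)-5-[(2R)-2,6-dimethylhept-5-en-1-yl]-3-methoxy-3,5-dimethyl-1,2-dioxolane (both C3 epimers)
Conditions: MeOH, camphorsulfonic acid (cat.), rt
Reagents that add atoms: methanol, CO
Why: Acid-catalysed exchange of the peroxyhemiketal OH for OMe (peroxyketal formation, as in lactol to methyl acetal) gives a storable precursor of the cation. C5 is a di-tert-alkyl peroxide carbon and is not involved, and the isopropylidene should survive catalytic acid at room temperature.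

Step 5
Reactants: 7 (5R)-5-[(2R)-2,6-dimethylhept-5-en-1-yl]-3-methoxy-3,5-dimethyl-1,2-dioxolane; 8 1-(tert-butyldimethylsilyloxy)-1-methoxyethene
Product: 10 methyl 2-[(3S,5R)-5-[(2R)-2,6-dimethylhept-5-en-1-yl]-3,5-dimethyl-1,2-dioxolan-3-yl]acetate, via peroxycarbenium ion 9 (not isolated)
Conditions: TiCl4, CH2Cl2, −78 °C
Reagents that add atoms: none
Why: Mukaiyama-type addition to a cyclic peroxycarbenium ion: TiCl4 ionises the exocyclic C3–OMe bond of both epimers of 7 to the same planar cation 9, which makes the step stereoconvergent at C3. Ketene acetal 8 is expected to approach anti to the larger C5 substituent (the β-branched chain, not CH3), so CH2CO2Me ends trans to the chain (3S); the minor 3R epimer is removed by chromatography. The isolated alkene is far less nucleophilic than 8, and C5 is untouched.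

Step 6
Reactants: 10 methyl 2-[(3S,5R)-5-[(2R)-2,6-dimethylhept-5-en-1-yl]-3,5-dimethyl-1,2-dioxolan-3-yl]acetate
Product: 12 methyl 2-[(3S,5R)-3,5-dimethyl-5-[(2R)-2-methyl-5-oxopentyl]-1,2-dioxolan-3-yl]acetate, via primary ozonide 11 (not isolated)
Conditions: O3, CH2Cl2/MeOH, −78 °C; then Me2S, −78 °C → rt
Reagents that add atoms: ozone, [O-][O+]=O
Why: Ozonolysis with reductive work-up cleaves the only C=C and gives the aldehyde at C5′. A dialkyl peroxide without α-hydrogen is inert to ozone and to dimethyl sulfide, so the O–O bond should survive, and no stereocentre is touched.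

Step 7
Reactants: 13 styrene; 14 5-bromopent-1-ene
Product: 15 [(1E)-5-bromopent-1-en-1-yl]benzene
Conditions: Grubbs II catalyst (cat.), excess 13, CH2Cl2, 40 °C
Reagents that add atoms: none
Why: Olefin cross-metathesis of a styrene with a terminal alkene; the conjugated, thermodynamically favoured E isomer is expected, and ethylene loss drives the reaction.

Step 8
Reactants: 15 [(1E)-5-bromopent-1-en-1-yl]benzene; 16 1-phenyl-1H-tetrazole-5-thiol
Product: 17 1-phenyl-5-{[(4E)-5-phenylpent-4-en-1-yl]sulfanyl}-1H-tetrazole
Conditions: K2CO3, DMF, rt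
Reagents that add atoms: none
Why: SN2 S-alkylation of the thiolate at the primary bromide; the alkene geometry is not affected.

Step 9
Reactants: 17 1-phenyl-5-{[(4E)-5-phenylpent-4-en-1-yl]sulfanyl}-1H-tetrazole
Product: 18 1-phenyl-5-{[(4E)-5-phenylpent-4-en-1-yl]sulfonyl}-1H-tetrazole
Conditions: (NH4)6Mo7O24·4H2O (cat.), 30% aq. H2O2, EtOH, 0 °C → rt
Reagents that add atoms: hydrogen peroxide, OO
Why: Molybdate-catalysed oxidation of the sulfide to the sulfone; these conditions oxidise sulfur and should leave the styrene alkene unepoxidised.

Step 10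
Reactants: 18 1-phenyl-5-{[(4E)-5-phenylpent-4-en-1-yl]sulfonyl}-1H-tetrazole; 12 methyl 2-[(3S,5R)-3,5-dimethyl-5-[(2R)-2-methyl-5-oxopentyl]-1,2-dioxolan-3-yl]acetate
Product: 20 methyl 2-[(3S,5R)-3,5-dimethyl-5-[(2R,5E,9E)-2-methyl-10-phenyldeca-5,9-dien-1-yl]-1,2-dioxolan-3-yl]acetate, via potassium sulfonyl carbanion 19 (not isolated)
Conditions: KHMDS, DME, −60 °C; then 12, −60 °C → rt
Reagents that add atoms: none
Why: Julia–Kocienski olefination: pre-formed 19 adds to 12, and Smiles rearrangement with loss of SO2 and the tetrazolone gives the C5′=C6′ alkene; phenyltetrazolyl sulfones with KHMDS in DME favour E. Pre-metalation leaves no free amide base to enolise the ester, and the peroxide carbons carry no hydrogen, so base-induced peroxide cleavage is not possible.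

Step 11
Reactants: 20 methyl 2-[(3S,5R)-3,5-dimethyl-5-[(2R,5E,9E)-2-methyl-10-phenyldeca-5,9-dien-1-yl]-1,2-dioxolan-3-yl]acetate
Product: 22 2-[(3S,5R)-3,5-dimethyl-5-[(2R,5E,9E)-2-methyl-10-phenyldeca-5,9-dien-1-yl]-1,2-dioxolan-3-yl]acetic acid, via lithium carboxylate 21 (not isolated)
Conditions: LiOH·H2O, THF/MeOH/H2O, 0 °C → rt; then 1 M HCl to pH 3
Reagents that add atoms: lithium hydroxide, [Li+].[OH-]
Why: Saponification of the methyl ester and protonation of 21 on acidic work-up. A di-tert-alkyl peroxide tolerates cold aqueous hydroxide, and no stereocentre is affected as long as the ester enolate is not formed.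

## Compound list

1 | (R)-(+)-citronellal, (3R)-3,7-dimethyloct-6-enal | C[C@H](CCC=C(C)C)CC=O | starting material
2 | (4R)-4,8-dimethylnon-7-en-1-yne | C[C@H](CCC=C(C)C)CC#C | intermediate
3 | dimethyl[(1E,4R)-2,4,8-trimethylnona-1,7-dien-1-yl]alumane | C[C@H](CCC=C(C)C)C/C(C)=C/[Al](C)C | intermediate (not isolated)
4 | (3E,6R)-4,6,10-trimethylundeca-3,9-dien-2-one | C[C@H](CCC=C(C)C)C/C(C)=C/C(C)=O | intermediate
5 | (4R,6R)-4-hydroperoxy-4,6,10-trimethylundec-9-en-2-one | C[C@H](CCC=C(C)C)C[C@@](C)(OO)CC(C)=O | intermediate (not isolated)
6 | (5R)-5-[(2R)-2,6-dimethylhept-5-en-1-yl]-3,5-dimethyl-1,2-dioxolan-3-ol (both C3 epimers) | C[C@H](CCC=C(C)C)C[C@]1(C)CC(C)(O)OO1 | intermediate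
7 | (5R)-5-[(2R)-2,6-dimethylhept-5-en-1-yl]-3-methoxy-3,5-dimethyl-1,2-dioxolane (both C3 epimers) | C[C@H](CCC=C(C)C)C[C@]1(C)CC(C)(OC)OO1 | intermediate
8 | 1-(tert-butyldimethylsilyloxy)-1-methoxyethene | C=C(OC)O[Si](C)(C)C(C)(C)C | starting material
9 | (5R)-5-[(2R)-2,6-dimethylhept-5-en-1-yl]-3,5-dimethyl-1,2-dioxolan-3-ylium (peroxycarbenium ion) | C[C@H](CCC=C(C)C)C[C@]1(C)CC(C)=[O+]O1 | intermediate (not isolated)
10 | methyl 2-[(3S,5R)-5-[(2R)-2,6-dimethylhept-5-en-1-yl]-3,5-dimethyl-1,2-dioxolan-3-yl]acetate | C[C@H](CCC=C(C)C)C[C@]1(C)C[C@@](C)(CC(=O)OC)OO1 | intermediate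
11 | methyl 2-[(3S,5R)-5-[(2R)-4-(5,5-dimethyl-1,2,3-trioxolan-4-yl)-2-methylbutyl]-3,5-dimethyl-1,2-dioxolan-3-yl]acetate (primary ozonide, both epimers at the trioxolane carbon) | C[C@H](CCC1OOOC1(C)C)C[C@]2(C)C[C@@](C)(CC(=O)OC)OO2 | intermediate (not isolated)
12 | methyl 2-[(3S,5R)-3,5-dimethyl-5-[(2R)-2-methyl-5-oxopentyl]-1,2-dioxolan-3-yl]acetate | C[C@H](CCC=O)C[C@]1(C)C[C@@](C)(CC(=O)OC)OO1 | intermediate
13 | styrene | C=Cc1ccccc1 | starting material
14 | 5-bromopent-1-ene | C=CCCCBr | starting material
15 | [(1E)-5-bromopent-1-en-1-yl]benzene | BrCCC/C=C/c1ccccc1 | intermediate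
16 | 1-phenyl-1H-tetrazole-5-thiol | Sc1nnnn1-c1ccccc1 | starting material
17 | 1-phenyl-5-{[(4E)-5-phenylpent-4-en-1-yl]sulfanyl}-1H-tetrazole | C(CC/C=C/c1ccccc1)Sc1nnnn1-c1ccccc1 | intermediate
18 | 1-phenyl-5-{[(4E)-5-phenylpent-4-en-1-yl]sulfonyl}-1H-tetrazole | O=S(=O)(CCC/C=C/c1ccccc1)c1nnnn1-c1ccccc1 | intermediate
19 | potassium (4E)-5-phenyl-1-[(1-phenyl-1H-tetrazol-5-yl)sulfonyl]pent-4-en-1-ide | [K+].[CH-](CC/C=C/c1ccccc1)S(=O)(=O)c1nnnn1-c1ccccc1 | intermediate (not isolated)
20 | methyl 2-[(3S,5R)-3,5-dimethyl-5-[(2R,5E,9E)-2-methyl-10-phenyldeca-5,9-dien-1-yl]-1,2-dioxolan-3-yl]acetate | C[C@H](CC/C=C/CC/C=C/c1ccccc1)C[C@]1(C)C[C@@](C)(CC(=O)OC)OO1 | intermediate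
21 | lithium 2-[(3S,5R)-3,5-dimethyl-5-[(2R,5E,9E)-2-methyl-10-phenyldeca-5,9-dien-1-yl]-1,2-dioxolan-3-yl]acetate | [Li+].C[C@H](CC/C=C/CC/C=C/c1ccccc1)C[C@]1(C)C[C@@](C)(CC(=O)[O-])OO1 | intermediate (not isolated)
22 | 2-[(3S,5R)-3,5-dimethyl-5-[(2R,5E,9E)-2-methyl-10-phenyldeca-5,9-dien-1-yl]-1,2-dioxolan-3-yl]acetic acid | C[C@H](CC/C=C/CC/C=C/c1ccccc1)C[C@]1(C)C[C@@](C)(CC(=O)O)OO1 | target

## Step count and least certain steps

Total step count: 11. Longest linear sequence: 8 (steps 1, 2, 3, 4, 5, 6, 10, 11); the sulfone branch (steps 7–9) joins at step 10.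

Step 3 (key step, Proposed new method). The most likely failure is low enantiofacial selectivity or slow turnover. Iminium formation from a β,β-disubstituted enone is slower, γ-deprotonation to a dienamine can scramble the alkene geometry before the C–O bond forms, and the peroxy enamine may close to the epoxide instead of being hydrolysed. The fallback uses known chemistry, sets out from 2 and returns at 6, and puts C5 on a stereospecific displacement instead of on catalyst face selection:
- Gold(I)-catalysed Markovnikov hydration of 2 gives (4R)-4,8-dimethylnon-7-en-2-one F1.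
- Catalytic enantioselective allylboration of this ketone, with an allylboronate and the enantiomer of a chiral 3,3′-disubstituted BINOL catalyst that gives the 4R carbinol, gives (4R,6R)-4,6,10-trimethylundeca-1,9-dien-4-ol F2.
- Tsuji–Wacker oxidation of the terminal alkene gives (4S,6R)-4-hydroxy-4,6,10-trimethylundec-9-en-2-one F3. The geometry is the same; the descriptor changes with the CIP priorities.
- NaBH4 gives (4S,6R)-4,6,10-trimethylundec-9-ene-2,4-diol F4 as both C2 epimers.
- Mesylation of the secondary hydroxyl alone gives (4S,6R)-4-hydroxy-4,6,10-trimethylundec-9-en-2-yl methanesulfonate F5.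
- KOt-Bu closes (2S)-2-[(2R)-2,6-dimethylhept-5-en-1-yl]-2,4-dimethyloxetane F6.
- Lewis-acid-promoted opening of the oxetane by ethereal H2O2 at the tertiary carbon, with inversion, gives (4R,6R)-4-hydroperoxy-4,6,10-trimethylundec-9-en-2-ol F7.
- Oxidation of the secondary alcohol (buffered Dess–Martin periodinane) gives 5, which closes to 6.

This costs seven more operations.

Step 5. The most likely failure is poor facial selectivity at C3, because CH3 and the CH2R chain at C5 differ only moderately in size. Ionisation of the endocyclic C–O bond instead of the methoxy group is a second risk. The fallback replaces substrate control by reagent control; it sets out from 7 and returns at 10. Cation 9, generated from 7 with a Lewis acid, is intercepted by the chlorotitanium enolate of 3-acetyl-4-isopropyl-1,3-thiazolidine-2-thione. The auxiliary is to be used as the enantiomer that reinforces the substrate bias. The product is 2-[(3S,5R)-5-[(2R)-2,6-dimethylhept-5-en-1-yl]-3,5-dimethyl-1,2-dioxolan-3-yl]-1-(4-isopropyl-2-thioxo-1,3-thiazolidin-3-yl)ethan-1-one F8. Methanolysis (MeOH, imidazole) releases the auxiliary and gives 10.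

Step 2. The most likely failure is incomplete or unselective acyl transfer from aluminium: methyl transfer from residual methylaluminium to the acid chloride, protodealumination, or loss of geometry in the product. The fallback forms the C–C bond by carbonyl addition; it sets out from 2 through 3 and returns at 4. Alane 3 is converted into its ate complex with n-BuLi and added to acetaldehyde to give (3E,6R)-4,6,10-trimethylundeca-3,9-dien-2-ol F9 as both C2 epimers. Oxidation with MnO2 gives 4.

Step 10. The most likely failure is deprotonation of the ester α-methylene by 19 followed by E1cB opening of the dioxolane; aldol self-condensation of 12 and erosion of E selectivity are lesser risks. The fallback moves the olefination ahead of the ester; it sets out from 7 and returns at 20. Ozonolysis of 7 gives (4R)-5-[(3R)-5-methoxy-3,5-dimethyl-1,2-dioxolan-3-yl]-4-methylpentanal F10, which has no acidic C–H near the peroxide. Julia–Kocienski olefination with 18 gives (3R)-5-methoxy-3,5-dimethyl-3-[(2R,5E,9E)-2-methyl-10-phenyldeca-5,9-dien-1-yl]-1,2-dioxolane F11. The peroxycarbenium addition of 8 under the conditions of step 5 then gives 20.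

Step 11. The most likely failure is hydroxide-induced retro-oxa-Michael opening and reclosure of the β-peroxy ester, which would scramble C3 or destroy the ring. The fallback never makes an ester; it sets out from 7 and returns at 22. Under the conditions of step 5, 7 is treated with 1,1-bis(trimethylsilyloxy)ethene, and aqueous work-up gives 2-[(3S,5R)-5-[(2R)-2,6-dimethylhept-5-en-1-yl]-3,5-dimethyl-1,2-dioxolan-3-yl]acetic acid F12. Ozonolysis gives 2-[(3S,5R)-3,5-dimethyl-5-[(2R)-2-methyl-5-oxopentyl]-1,2-dioxolan-3-yl]acetic acid F13. Julia–Kocienski olefination with one extra equivalent of 19, to absorb the acid proton, gives 22 directly.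

## Further compounds

F1 | step 3 | (4R)-4,8-dimethylnon-7-en-2-one | C[C@H](CCC=C(C)C)CC(C)=O
F2 | step 3 | (4R,6R)-4,6,10-trimethylundeca-1,9-dien-4-ol | C[C@H](CCC=C(C)C)C[C@](C)(O)CC=C
F3 | step 3 | (4S,6R)-4-hydroxy-4,6,10-trimethylundec-9-en-2-one | C[C@H](CCC=C(C)C)C[C@](C)(O)CC(C)=O
F4 | step 3 | (4S,6R)-4,6,10-trimethylundec-9-ene-2,4-diol (both C2 epimers) | C[C@H](CCC=C(C)C)C[C@](C)(O)CC(C)O
F5 | step 3 | (4S,6R)-4-hydroxy-4,6,10-trimethylundec-9-en-2-yl methanesulfonate (both C2 epimers) | C[C@H](CCC=C(C)C)C[C@](C)(O)CC(C)OS(C)(=O)=O
F6 | step 3 | (2S)-2-[(2R)-2,6-dimethylhept-5-en-1-yl]-2,4-dimethyloxetane (both C4 epimers) | C[C@H](CCC=C(C)C)C[C@@]1(C)CC(C)O1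
F7 | step 3 | (4R,6R)-4-hydroperoxy-4,6,10-trimethylundec-9-en-2-ol (both C2 epimers) | C[C@H](CCC=C(C)C)C[C@@](C)(OO)CC(C)O
F8 | step 5 | 2-[(3S,5R)-5-[(2R)-2,6-dimethylhept-5-en-1-yl]-3,5-dimethyl-1,2-dioxolan-3-yl]-1-(4-isopropyl-2-thioxo-1,3-thiazolidin-3-yl)ethan-1-one (the structure does not show the hand of the auxiliary) | C[C@H](CCC=C(C)C)C[C@]1(C)C[C@@](C)(CC(=O)N2C(=S)SCC2C(C)C)OO1
F9 | step 2 | (3E,6R)-4,6,10-trimethylundeca-3,9-dien-2-ol (both C2 epimers) | C[C@H](CCC=C(C)C)C/C(C)=C/C(C)O
F10 | step 10 | (4R)-5-[(3R)-5-methoxy-3,5-dimethyl-1,2-dioxolan-3-yl]-4-methylpentanal (both epimers at the methoxy carbon) | C[C@H](CCC=O)C[C@]1(C)CC(C)(OC)OO1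
F11 | step 10 | (3R)-5-methoxy-3,5-dimethyl-3-[(2R,5E,9E)-2-methyl-10-phenyldeca-5,9-dien-1-yl]-1,2-dioxolane (both epimers at the methoxy carbon) | C[C@H](CC/C=C/CC/C=C/c1ccccc1)C[C@]1(C)CC(C)(OC)OO1
F12 | step 11 | 2-[(3S,5R)-5-[(2R)-2,6-dimethylhept-5-en-1-yl]-3,5-dimethyl-1,2-dioxolan-3-yl]acetic acid | C[C@H](CCC=C(C)C)C[C@]1(C)C[C@@](C)(CC(=O)O)OO1
F13 | step 11 | 2-[(3S,5R)-3,5-dimethyl-5-[(2R)-2-methyl-5-oxopentyl]-1,2-dioxolan-3-yl]acetic acid | C[C@H](CCC=O)C[C@]1(C)C[C@@](C)(CC(=O)O)OO1
A1 | alternative 1 | methyl (2E,7R)-3,7,11-trimethyl-5-methylidenedodeca-2,10-dienoate | C[C@H](CCC=C(C)C)CC(=C)C/C(C)=C/C(=O)OC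
A2 | alternative 1 | methyl (2E,7R)-5-hydroperoxy-3,5,7,11-tetramethyldodeca-2,10-dienoate (both C5 epimers) | C[C@H](CCC=C(C)C)CC(C)(OO)C/C(C)=C/C(=O)OC
A3 | alternative 2 | triethyl{[(4R)-2-methoxy-4,8-dimethylnon-7-en-2-yl]peroxy}silane (both C2 epimers) | C[C@H](CCC=C(C)C)CC(C)(OC)OO[Si](CC)(CC)CC
A4 | alternative 2 | methyl 3-methylbut-3-enoate | C=C(C)CC(=O)OC
A5 | alternative 3 | 3,5-dimethoxy-3,5-dimethyl-1,2-dioxolane | COC1(C)CC(C)(OC)OO1
A6 | alternative 3 | methyl 2-(5-methoxy-3,5-dimethyl-1,2-dioxolan-3-yl)acetate (racemic) | COC1(C)CC(C)(CC(=O)OC)OO1
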